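**Retrosynthetic overview** (ring numbering: C1 = CMe2, C2 = CHCl, C3 = C(=C7H–C8H2Br), C4 = CHCl, C5 = CH2, C6 = CHBr)
1. Target 16 ⇐ allylic alcohol 15 (C8–OH → Br) ⇐ spiro-oxetan-2-one 13 by thermal loss of CO2, which unveils C3=C7 with C8 held cis to C2; C6–Br ⇐ C6–OH (inversion) ⇐ C6=O.
2. Key disconnection: C1–C2 and C3–C4 in one Diels–Alder reaction of chlorodiene 9 (C4=C5–C6(OTBS)=C1Me2) with the (Z)-chloromethylidene-β-lactone 5, a stereodefined 1-chloroallene equivalent (C2, C3, C7, C8 plus one carbon that later leaves as CO2).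
3. Enabling feature: the exocyclic alkylidene carbon C3 of the cyclohexane ring lies between the two CHCl carbons C2 and C4, so C2–C3(=C7) is the retron of an allene adding through C2=C3, and C4–C5–C6–C1 is a 1-chloro-3-oxy-diene (C6–Br ⇐ C6–O).
4. Stereocontrol: the single C7 stereocentre of 5 (from (R)-glyceraldehyde acetonide) fixes the diene face, endo addition makes both C–Cl bonds cis, and C7 is then destroyed.
5. Ring order: oxetan-2-one (step 4) → cyclohexane (step 7) → oxetanone excised as CO2 (step 10).

Key step: step 7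

Remark: the target is read from the SMILES as (2S,3Z,4S,6S), with CH2Br cis to C2, the two chlorines cis to each other and bromine trans to both; TBDPS = tert-butyldiphenylsilyl, TBS = tert-butyldimethylsilyl.

Step 1
Reactants: 1 (R)-2,2-dimethyl-1,3-dioxolane-4-carbaldehyde
Product: 2 (S)-4-ethynyl-2,2-dimethyl-1,3-dioxolane
Conditions: dimethyl (1-diazo-2-oxopropyl)phosphonate, K2CO3, MeOH, 0 °C → rt
Reagents that add atoms: dimethyl (1-diazo-2-oxopropyl)phosphonate, CC(=O)C(=[N+]=[N-])P(=O)(OC)OC
Why: Ohira–Bestmann (Seyferth–Gilbert) homologation turns the aldehyde into the terminal alkyne under mild carbonate conditions that should leave the oxygenated stereocentre untouched (the descriptor changes from R to S only because the CIP priorities change).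

Step 2
Reactants: 2 (S)-4-ethynyl-2,2-dimethyl-1,3-dioxolane
Product: 3 (S)-but-3-yne-1,2-diol
Conditions: 1 M HCl, THF–H2O, rt
Reagents that add atoms: none
Why: Acid-catalysed acetal hydrolysis should release the diol without involving the stereocentre.

Step 3
Reactants: 3 (S)-but-3-yne-1,2-diol
Product: 4 (S)-1-[(tert-butyldiphenylsilyl)oxy]but-3-yn-2-ol
Conditions: TBDPSCl (1.0 equiv), imidazole, CH2Cl2, −20 → 0 °C
Reagents that add atoms: tert-butyl(chloro)diphenylsilane, CC(C)(C)[Si](Cl)(c1ccccc1)c1ccccc1
Why: Sterically controlled silylation should select the primary hydroxyl and leave the propargylic hydroxyl free for lactone formation.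

Step 4
Reactants: 4 (S)-1-[(tert-butyldiphenylsilyl)oxy]but-3-yn-2-ol
Product: 5 (4S)-4-{[(tert-butyldiphenylsilyl)oxy]methyl}-3-[(Z)-chloromethylidene]oxetan-2-one
Conditions: PdCl2 (10 mol%), CuCl2 (3 equiv), CO (1–20 bar), THF, rt
Reagents that add atoms: carbon monoxide, [C-]#[O+]; copper dichloride CuCl2, Cl[Cu]Cl
Why: PdCl2-catalysed chlorocarbonylative lactonisation of a 2-alkynol: syn alkoxycarbonylpalladation of the alkyne by the hydroxyl (four-membered ring closure) and chloride transfer from CuCl2 to the vinyl–palladium bond should place Cl cis to the lactone C=O (Z) while the carbinol C–O bond, and so the S centre, is untouched; CuCl2 returns zerovalent palladium to divalent palladium.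

Step 5
Reactants: 6 2-methylpropanoyl chloride (isobutyryl chloride); 7 acetylene
Product: 8 (E)-1-chloro-4-methylpent-1-en-3-one
Conditions: AlCl3, acetylene (bubbled), CH2Cl2, 0 °C → rt
Reagents that add atoms: none
Why: Friedel–Crafts-type acylation of acetylene, in which the vinyl cation is captured by chloride, should give the β-chlorovinyl ketone as the thermodynamically preferred E isomer.

Step 6
Reactants: 8 (E)-1-chloro-4-methylpent-1-en-3-one
Product: 9 (E)-tert-butyl[(1-chloro-4-methylpenta-1,3-dien-3-yl)oxy]dimethylsilane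
Conditions: TBSOTf, i-Pr2NEt, CH2Cl2, −78 → 0 °C
Reagents that add atoms: tert-butyldimethylsilyl trifluoromethanesulfonate, CC(C)(C)[Si](C)(C)OS(=O)(=O)C(F)(F)F
Why: Soft enolisation (silyl triflate with a hindered amine) at the only enolisable position, the isopropyl methine, should give the fully substituted silyl dienol ether with the E chloroalkene retained, the hindered base avoiding addition–elimination at the chlorovinyl carbon.

Step 7
Reactants: 5 (4S)-4-{[(tert-butyldiphenylsilyl)oxy]methyl}-3-[(Z)-chloromethylidene]oxetan-2-one; 9 (E)-tert-butyl[(1-chloro-4-methylpenta-1,3-dien-3-yl)oxy]dimethylsilane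
Product: 11 (3S,4S,5R,9S)-3-{[(tert-butyldiphenylsilyl)oxy]methyl}-5,9-dichloro-6,6-dimethyl-2-oxaspiro[3.5]nonane-1,7-dione, via silyl enol ether cycloadduct 10 (not isolated)
Conditions: 9 (3 equiv), BHT (cat.), PhMe (2 M), 85 °C, sealed tube (or CH2Cl2, 12 kbar, 25 °C); then Et3N·3HF, THF, 0 °C
Reagents that add atoms: none
Why: A normal-electron-demand Diels–Alder reaction in which the strained oxetanone C=O activates the exocyclic C2=C3 bond of 5, so that 5 acts as a configurationally defined 1-chloroallene equivalent; the closest known reaction types are the [4+2] cycloadditions of α-alkylidene-β-lactones (allene equivalents) and of fully substituted 2-silyloxydienes with hindered dienophiles. The cyclohexene ring closes by a concerted, asynchronous suprafacial [4+2] addition that forms C1–C2 and C3–C4 together, the 6-silyloxy and 4-chloro groups of 9 both directing the nucleophilic terminus C1 to the β-carbon C2 and C4 to the carbonyl-bearing C3. C2 and C4 are set by the endo transition state: the lactone C=O and the Z chlorine on C2 lie under the diene (the exo position at C2, wedged between the two C1 methyls, takes the hydrogen), so both C–Cl bonds end cis to each other and to the lactone carbonyl. The spiro centre C3 and the absolute configuration are set by the C7 stereocentre of the oxetanone, the diene adding to the face anti to CH2OTBDPS, which leaves C8 cis to C2 across the four-membered ring. The step needs regio-, endo- and facial selectivity and a concerted course: the reinforcing donor pattern of 9, the rigid planar lactone and the absence of a Lewis acid (no enolate that could expel the C2 chloride) should secure these, a hetero-Diels–Alder path through C=C–C=O is blocked because it would put a double bond inside the oxetane ring, and the nonpolar medium or high pressure should hold back loss of CO2 from 5. Buffered fluoride then cleaves only the silyl enol ether, giving the C6 ketone by protonation at C5.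

Step 8
Reactants: 11 (3S,4S,5R,9S)-3-{[(tert-butyldiphenylsilyl)oxy]methyl}-5,9-dichloro-6,6-dimethyl-2-oxaspiro[3.5]nonane-1,7-dione
Product: 12 (3S,4S,5R,7R,9S)-3-{[(tert-butyldiphenylsilyl)oxy]methyl}-5,9-dichloro-7-hydroxy-6,6-dimethyl-2-oxaspiro[3.5]nonan-1-one
Conditions: NaBH4, CeCl3·7H2O, MeOH–THF, −78 °C
Reagents that add atoms: none
Why: Luche reduction: in the chair with both chlorines equatorial, hydride should add axially to the C6 carbonyl, away from the axial C1 methyl, to give the equatorial alcohol cis to both chlorines, while the buffered low-temperature conditions should spare the β-lactone and avoid β-elimination of the C4 chloride.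

Step 9
Reactants: 12 (3S,4S,5R,7R,9S)-3-{[(tert-butyldiphenylsilyl)oxy]methyl}-5,9-dichloro-7-hydroxy-6,6-dimethyl-2-oxaspiro[3.5]nonan-1-one
Product: 13 (3S,4S,5S,7S,9S)-7-bromo-3-{[(tert-butyldiphenylsilyl)oxy]methyl}-5,9-dichloro-6,6-dimethyl-2-oxaspiro[3.5]nonan-1-one
Conditions: CBr4, PPh3, PhMe, 0 → 60 °C
Reagents that add atoms: tetrabromomethane, BrC(Br)(Br)Br
Why: Appel reaction: SN2 displacement of the oxyphosphonium group by bromide with inversion should turn the all-cis alcohol into the bromide trans to both chlorines (the C6 configuration of the target), the equatorial leaving group having no anti-periplanar hydrogen for E2 elimination.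

Step 10
Reactants: 13 (3S,4S,5S,7S,9S)-7-bromo-3-{[(tert-butyldiphenylsilyl)oxy]methyl}-5,9-dichloro-6,6-dimethyl-2-oxaspiro[3.5]nonan-1-one
Product: 14 (2Z)-2-[(2S,4S,6S)-4-bromo-2,6-dichloro-3,3-dimethylcyclohexylidene]ethyl tert-butyldiphenylsilyl ether
Conditions: PhMe (0.02 M), 140 °C, sealed tube
Reagents that add atoms: none
Why: Thermal retro-[2+2] cycloreversion of the β-lactone (loss of CO2) is stereospecific with retention, so C8, which is cis to C2 on the oxetanone, should end cis to C2 on the new C3=C7 double bond (Z) while the C7 stereocentre is consumed.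

Step 11
Reactants: 14 (2Z)-2-[(2S,4S,6S)-4-bromo-2,6-dichloro-3,3-dimethylcyclohexylidene]ethyl tert-butyldiphenylsilyl ether
Product: 15 (2Z)-2-[(2S,4S,6S)-4-bromo-2,6-dichloro-3,3-dimethylcyclohexylidene]ethan-1-ol
Conditions: HF·pyridine, THF, 0 °C → rt
Reagents that add atoms: none
Why: Fluoride-mediated silyl ether cleavage (Si–F bond formation) under weakly acidic conditions should free the primary allylic alcohol without touching the allylic chlorides or the secondary bromide.

Step 12
Reactants: 15 (2Z)-2-[(2S,4S,6S)-4-bromo-2,6-dichloro-3,3-dimethylcyclohexylidene]ethan-1-ol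
Product: 16 (2S,3Z,4S,6S)-6-bromo-3-(2-bromoethylidene)-2,4-dichloro-1,1-dimethylcyclohexane (CNP0156384.1)
Conditions: CBr4, PPh3, CH2Cl2, 0 °C
Reagents that add atoms: tetrabromomethane, BrC(Br)(Br)Br
Why: Appel reaction on a primary allylic alcohol at low temperature should give the allylic bromide by direct SN2 displacement without allylic transposition, so the Z geometry and the three ring stereocentres are kept.

**Compound list**
1 | (R)-2,2-dimethyl-1,3-dioxolane-4-carbaldehyde | O=C[C@H]1COC(C)(C)O1 | starting material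
2 | (S)-4-ethynyl-2,2-dimethyl-1,3-dioxolane | C#C[C@H]1COC(C)(C)O1 | intermediate
3 | (S)-but-3-yne-1,2-diol | C#C[C@H](O)CO | intermediate
4 | (S)-1-[(tert-butyldiphenylsilyl)oxy]but-3-yn-2-ol | C#C[C@H](O)CO[Si](c1ccccc1)(c1ccccc1)C(C)(C)C | intermediate
5 | (4S)-4-{[(tert-butyldiphenylsilyl)oxy]methyl}-3-[(Z)-chloromethylidene]oxetan-2-one (Cl cis to the lactone C=O) | Cl/C=C1\C(=O)O[C@@H]1CO[Si](c2ccccc2)(c2ccccc2)C(C)(C)C | intermediate
6 | 2-methylpropanoyl chloride | CC(C)C(Cl)=O | starting material
7 | acetylene | C#C | starting material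
8 | (E)-1-chloro-4-methylpent-1-en-3-one | CC(C)C(=O)/C=C/Cl | intermediate
9 | (E)-tert-butyl[(1-chloro-4-methylpenta-1,3-dien-3-yl)oxy]dimethylsilane | CC(C)=C(O[Si](C)(C)C(C)(C)C)/C=C/Cl | intermediate
10 | (3S,4S,5S,9R)-7-[(tert-butyldimethylsilyl)oxy]-3-{[(tert-butyldiphenylsilyl)oxy]methyl}-5,9-dichloro-8,8-dimethyl-2-oxaspiro[3.5]non-6-en-1-one (both Cl cis to the lactone C=O; CH2OTBDPS cis to the CHCl–CMe2 carbon across the oxetanone) | CC1(C)C(O[Si](C)(C)C(C)(C)C)=C[C@H](Cl)[C@]2(C(=O)O[C@@H]2CO[Si](c3ccccc3)(c3ccccc3)C(C)(C)C)[C@@H]1Cl | intermediate (not isolated)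
11 | (3S,4S,5R,9S)-3-{[(tert-butyldiphenylsilyl)oxy]methyl}-5,9-dichloro-6,6-dimethyl-2-oxaspiro[3.5]nonane-1,7-dione | CC1(C)C(=O)C[C@H](Cl)[C@]2(C(=O)O[C@@H]2CO[Si](c3ccccc3)(c3ccccc3)C(C)(C)C)[C@@H]1Cl | intermediate
12 | (3S,4S,5R,7R,9S)-3-{[(tert-butyldiphenylsilyl)oxy]methyl}-5,9-dichloro-7-hydroxy-6,6-dimethyl-2-oxaspiro[3.5]nonan-1-one (OH cis to both Cl) | CC1(C)[C@H](O)C[C@H](Cl)[C@]2(C(=O)O[C@@H]2CO[Si](c3ccccc3)(c3ccccc3)C(C)(C)C)[C@@H]1Cl | intermediate
13 | (3S,4S,5S,7S,9S)-7-bromo-3-{[(tert-butyldiphenylsilyl)oxy]methyl}-5,9-dichloro-6,6-dimethyl-2-oxaspiro[3.5]nonan-1-one (Br trans to both Cl) | CC1(C)[C@@H](Br)C[C@H](Cl)[C@]2(C(=O)O[C@@H]2CO[Si](c3ccccc3)(c3ccccc3)C(C)(C)C)[C@@H]1Cl | intermediate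
14 | (2Z)-2-[(2S,4S,6S)-4-bromo-2,6-dichloro-3,3-dimethylcyclohexylidene]ethyl tert-butyldiphenylsilyl ether | CC1(C)[C@@H](Br)C[C@H](Cl)/C(=C/CO[Si](c2ccccc2)(c2ccccc2)C(C)(C)C)[C@@H]1Cl | intermediate
15 | (2Z)-2-[(2S,4S,6S)-4-bromo-2,6-dichloro-3,3-dimethylcyclohexylidene]ethan-1-ol | CC1(C)[C@@H](Br)C[C@H](Cl)/C(=C/CO)[C@@H]1Cl | intermediate
16 | (2S,3Z,4S,6S)-6-bromo-3-(2-bromoethylidene)-2,4-dichloro-1,1-dimethylcyclohexane | CC1(C)[C@@H](Br)C[C@H](Cl)/C(=C/CBr)[C@@H]1Cl | target

**Step count**
Total steps: 12. Longest linear sequence: 10 steps (steps 1–4 and 7–12).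

**Steps most likely to fail**

1. Step 7. The two hindered partners may combine so slowly that thermal cycloreversion of 5 to a chloroallene and CO2, or erosion of endo control, overtakes the cycloaddition. The fallback sets out from 5 (and 9) and returns at 11; it makes the same two bonds on a chelated aldehyde. Lactone 5 would be reduced with DIBAL-H (CH2Cl2, −78 → 0 °C) to the diol (3S)-4-[(tert-butyldiphenylsilyl)oxy]-2-(chloromethylidene)butane-1,3-diol F1. TEMPO/PhI(OAc)2 should oxidise only the primary allylic hydroxyl, giving the hydroxy enal F2. F2 and 9 would then be combined in the presence of MgBr2·OEt2 (CH2Cl2, −40 °C), where the chelate between the aldehyde oxygen and the free hydroxyl takes the place of the oxetanone ring in fixing the face. Cleavage of the silyl enol ether with Et3N·3HF should give the keto hydroxy aldehyde F3. Pinnick oxidation (NaClO2, NaH2PO4, 2-methylbut-2-ene) would give the β-hydroxy acid F4. Carboxyl activation with benzenesulfonyl chloride in pyridine (0 °C) should close the β-lactone with retention at the carbinol carbon to give ketone 11.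

2. Step 9. Substitution at the carbinol carbon next to the quaternary C1 may stall, giving way to ring contraction by a 1,2-shift or to attack of the phosphine on the β-lactone. The fallback sets out from 12 and returns at 13. Alcohol 12 would be converted with Tf2O and pyridine (CH2Cl2, −30 °C) into the isolated secondary triflate F5. F5 would be displaced with Bu4NBr in toluene at room temperature (SN2 with inversion, in a non-ionising medium) to give bromide 13.

3. Step 10. The temperature needed for CO2 loss may also cause loss of HBr from the axial secondary bromide or migration of the newly allylic chlorides. The fallback sets out from 12 and returns at 16; it introduces both bromines only after the cycloreversion. Alcohol 12 would be silylated (Et3SiCl, imidazole, CH2Cl2) to the triethylsilyl ether F6. Thermolysis of F6 (PhMe, 140 °C) should give the alkene bis-silyl ether F7. HF·pyridine would remove both silyl groups to give the diol F8. One Appel reaction (CBr4, PPh3, PhMe, 0 → 60 °C) would then convert both hydroxyls into bromides, with inversion at C6 and direct displacement at C8, to give the target 16.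

Further compounds
F1 | step 7 | (3S)-4-[(tert-butyldiphenylsilyl)oxy]-2-(chloromethylidene)butane-1,3-diol (Cl cis to CH2OH) | Cl/C=C(\CO)[C@H](O)CO[Si](c1ccccc1)(c1ccccc1)C(C)(C)C
F2 | step 7 | (3S)-4-[(tert-butyldiphenylsilyl)oxy]-2-(chloromethylidene)-3-hydroxybutanal (Cl cis to CHO) | Cl/C=C(\C=O)[C@H](O)CO[Si](c1ccccc1)(c1ccccc1)C(C)(C)C
F3 | step 7 | 1-{(1S)-2-[(tert-butyldiphenylsilyl)oxy]-1-hydroxyethyl}-2,6-dichloro-3,3-dimethyl-4-oxocyclohexane-1-carbaldehyde (both Cl cis to CHO) | CC1(C)C(=O)C[C@H](Cl)[C@@](C=O)([C@H](O)CO[Si](c2ccccc2)(c2ccccc2)C(C)(C)C)[C@@H]1Cl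
F4 | step 7 | 1-{(1S)-2-[(tert-butyldiphenylsilyl)oxy]-1-hydroxyethyl}-2,6-dichloro-3,3-dimethyl-4-oxocyclohexane-1-carboxylic acid (both Cl cis to CO2H) | CC1(C)C(=O)C[C@H](Cl)[C@@](C(=O)O)([C@H](O)CO[Si](c2ccccc2)(c2ccccc2)C(C)(C)C)[C@@H]1Cl
F5 | step 9 | trifluoromethanesulfonate of alcohol 12 (OTf cis to both Cl) | CC1(C)[C@H](OS(=O)(=O)C(F)(F)F)C[C@H](Cl)[C@]2(C(=O)O[C@@H]2CO[Si](c3ccccc3)(c3ccccc3)C(C)(C)C)[C@@H]1Cl
F6 | step 10 | triethylsilyl ether of alcohol 12 | CC1(C)[C@H](O[Si](CC)(CC)CC)C[C@H](Cl)[C@]2(C(=O)O[C@@H]2CO[Si](c3ccccc3)(c3ccccc3)C(C)(C)C)[C@@H]1Cl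
F7 | step 10 | (Z)-alkylidene bis-silyl ether from F6 (C6–OSiEt3 cis to both Cl; CH2OTBDPS cis to C2) | CC1(C)[C@H](O[Si](CC)(CC)CC)C[C@H](Cl)/C(=C/CO[Si](c2ccccc2)(c2ccccc2)C(C)(C)C)[C@@H]1Cl
F8 | step 10 | 3,5-dichloro-4-[(Z)-2-hydroxyethylidene]-2,2-dimethylcyclohexan-1-ol (OH cis to both Cl; CH2OH cis to C2) | CC1(C)[C@H](O)C[C@H](Cl)/C(=C/CO)[C@@H]1Cl
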